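**Retrosynthetic overview**
- The quinone of ring B is unmasked last by oxidising the para-related C3'/C6' methoxy pair, after the C5 methyl ether peri to the C4 carbonyl is cleaved; both go back to 3,5,7-trimethoxy-2-(2,3,4,6-tetramethoxyphenyl)chromen-4-one.
- Ring C is cut at three bonds in one operation: O1–C8a and C4–C4a (aryne insertion into the C–O bond of a carboxylic acid) and O1–C2 (conjugate addition–elimination).
- The feature that carries the plan: ring A bears O1 on C8a, the acyl carbon C4 on the adjacent C4a and a methoxy group on C5 next to C4a. This contiguous O/acyl/O pattern is what carboxylate addition to a 3-alkoxyaryne delivers. C2 already sits at enol-ether oxidation level in the acid, so no oxidation is needed to reach the chromone.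
- The aryne precursor comes from 3,5-dimethoxyphenol by carbamate-directed ortho-silylation and triflation. The acid, which carries C4, C3(OMe), C2 and ring B, comes from 1,2,3,5-tetramethoxybenzene by lithiation/Weinreb acylation, methoxycarbonylation, enolate O-methylation and saponification.
- Rings A and B are bought; ring C is the only ring formed.

Key step: step 8

Remark: the target has no stereocentre. The enol ether ester and the derived acid are drawn as the E isomers (carboxyl group cis to the β-methoxy group); either geometric isomer or a mixture would serve, because the alkene geometry is erased during ring closure.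

**Step 1**
Reactants: 1 3,5-dimethoxyphenol
Product: 2 3,5-dimethoxyphenyl N-isopropylcarbamate
Conditions: iPrNCO, Et3N (cat.), CH2Cl2, rt
Reagents that add atoms: isopropyl isocyanate, CC(C)N=C=O
Why: amine-catalysed addition of a phenol to an isocyanate (carbamoylation) should give the secondary carbamate, which directs ortho-metalation and can later be removed under mild base.

**Step 2**
Reactants: 2 3,5-dimethoxyphenyl N-isopropylcarbamate
Product: 6 3,5-dimethoxy-2-(trimethylsilyl)phenyl N-isopropylcarbamate, via N-silyl carbamate 3 (not isolated), via ortho-lithio N-silyl carbamate 4 (not isolated), via N,C-bis(trimethylsilyl) carbamate 5 (not isolated)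
Conditions: Me3SiOTf, TMEDA, Et2O, 0 °C to rt; n-BuLi, TMEDA, −78 °C; Me3SiCl, −78 °C to rt; aq. NaHSO4
Reagents that add atoms: chlorotrimethylsilane, C[Si](C)(C)Cl
Why: directed ortho-metalation, in which the N-silylated carbamate is the strongest director on the ring, so n-BuLi–TMEDA should remove the proton between the carbamate oxygen and a methoxy group (C2 and C6 are equivalent) rather than the one between the two methoxy groups, Me3SiCl traps the aryllithium, and the N–Si bond is hydrolysed on work-up.

**Step 3**
Reactants: 6 3,5-dimethoxy-2-(trimethylsilyl)phenyl N-isopropylcarbamate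
Product: 8 3,5-dimethoxy-2-(trimethylsilyl)phenyl trifluoromethanesulfonate, via 3,5-dimethoxy-2-(trimethylsilyl)phenol 7 (not isolated)
Conditions: DBU, Et2NH, MeCN, 40 °C; then PhNTf2, rt
Reagents that add atoms: N-phenylbis(trifluoromethanesulfonimide), O=S(=O)(N(c1ccccc1)S(=O)(=O)C(F)(F)F)C(F)(F)F
Why: E1cB cleavage of the secondary carbamate by DBU (the isocyanate released is captured by diethylamine) followed by O-triflation of the phenoxide in the same pot should give the ortho-silylaryl triflate without exposing the C–Si bond to acid.

**Step 4**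
Reactants: 9 1,2,3,5-tetramethoxybenzene; 10 N,2-dimethoxy-N-methylacetamide
Product: 12 2-methoxy-1-(2,3,4,6-tetramethoxyphenyl)ethan-1-one, via 2,3,4,6-tetramethoxyphenyllithium 11 (not isolated)
Conditions: n-BuLi, TMEDA, THF, 0 °C; then 10, −78 °C to 0 °C; 1 M aq. HCl
Reagents that add atoms: none
Why: ortho-lithiation between two methoxy groups (the two free ring positions are equivalent) followed by Weinreb ketone synthesis, whose chelated tetrahedral intermediate prevents over-addition, should give the aryl ketone without the ether cleavage that Lewis-acid acylation risks.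

**Step 5**
Reactants: 12 2-methoxy-1-(2,3,4,6-tetramethoxyphenyl)ethan-1-one; 13 dimethyl carbonate
Product: 14 methyl 2-methoxy-3-oxo-3-(2,3,4,6-tetramethoxyphenyl)propanoate (racemic; the enolisable C2 centre is removed in step 6)
Conditions: NaH, THF, reflux; then cold 1 M aq. HCl
Reagents that add atoms: none
Why: crossed Claisen condensation (methoxycarbonylation of the ketone enolate with dimethyl carbonate), driven by deprotonation of the β-keto ester formed, with self-condensation suppressed by the hindered aryl ketone.

**Step 6**
Reactants: 14 methyl 2-methoxy-3-oxo-3-(2,3,4,6-tetramethoxyphenyl)propanoate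
Product: 16 methyl (E)-2,3-dimethoxy-3-(2,3,4,6-tetramethoxyphenyl)prop-2-enoate, via potassium enolate 15 (not isolated)
Conditions: KN(SiMe3)2, THF–DMPU, −78 °C; Me2SO4, −78 °C to 0 °C
Reagents that add atoms: dimethyl sulfate, COS(=O)(=O)OC
Why: O-alkylation of a β-keto ester enolate, favoured by a dissociated potassium enolate in a dipolar aprotic medium, a hard methylating agent and an already fully substituted α-carbon that disfavours C-methylation.

**Step 7**
Reactants: 16 methyl (E)-2,3-dimethoxy-3-(2,3,4,6-tetramethoxyphenyl)prop-2-enoate
Product: 17 (E)-2,3-dimethoxy-3-(2,3,4,6-tetramethoxyphenyl)prop-2-enoic acid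
Conditions: LiOH, THF–MeOH–H2O, 50 °C; then 1 M aq. HCl to pH 4, 0 °C
Reagents that add atoms: lithium hydroxide, [Li+].[OH-]
Why: saponification of the methyl ester by acyl–oxygen cleavage, in which the β-carbon is shielded from hydroxide by the di-ortho-substituted aryl group and cold, brief acidification should spare the enol ether.

**Step 8**
Reactants: 8 3,5-dimethoxy-2-(trimethylsilyl)phenyl trifluoromethanesulfonate; 17 (E)-2,3-dimethoxy-3-(2,3,4,6-tetramethoxyphenyl)prop-2-enoic acid
Product: 20 3,5,7-trimethoxy-2-(2,3,4,6-tetramethoxyphenyl)-4H-chromen-4-one, via 3,5-dimethoxybenzyne 18 (not isolated), via cesium 2-acylphenoxide 19 (not isolated)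
Conditions: 8 (1.5 equiv), CsF (4 equiv), THF, 125 °C, sealed tube
Reagents that add atoms: none
Why: Proposed new method: fluoride strips the silyl group from 8 and triflate leaves to give aryne 18, whose carbon remote from the flanking methoxy group (the future C8a) is attacked by the carboxylate oxygen of 17; the aryl anion that appears at the future C4a, next to the C5 methoxy group, then adds to the ester carbonyl through a four-membered alkoxide that opens to the 2-acylphenoxide 19, a net insertion of the aryne into the acid C–O bond that forms O1–C8a and C4–C4a. Phenoxide 19 should then close ring C by 6-endo-trig conjugate addition to the β-methoxy enone carbon C2 and loss of methoxide, forming O1–C2 and giving the chromone oxidation level directly. The closest known reaction type is the CsF-mediated insertion of arynes into the C–O bond of carboxylic acids to give ortho-hydroxyaryl ketones, with oxa-Michael closure to chroman-4-ones in the case of α,β-unsaturated acids, together with the base-induced closure of 2'-hydroxy β-alkoxy enones to chromones; the combination on a β-alkoxyacrylic acid with a hindered, tetrasubstituted alkene has not been shown. The step needs regioselective carboxylate addition, which the inductively withdrawing methoxy group secures by making the distal aryne carbon the electrophilic one and placing the developing negative charge beside the C–O bond. It also needs acyl transfer to outrun protonation of the aryl anion, which the high temperature and the excess of aryne precursor are meant to favour. No stereocentre is formed, and the alkene geometry of 17 does not matter because C2 becomes tetrahedral before methoxide leaves.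

**Step 9**
Reactants: 20 3,5,7-trimethoxy-2-(2,3,4,6-tetramethoxyphenyl)-4H-chromen-4-one
Product: 21 5-hydroxy-3,7-dimethoxy-2-(2,3,4,6-tetramethoxyphenyl)-4H-chromen-4-one
Conditions: BCl3 (1.2 equiv), CH2Cl2, −78 °C to 0 °C; aq. NaHCO3
Reagents that add atoms: none
Why: chelation-controlled ether cleavage, in which BCl3 binds the C4 carbonyl and the peri C5 methoxy oxygen in a six-membered chelate and chloride removes that methyl group by SN2 attack, while the C3 methoxy group (five-membered chelate only) and the ring B ethers should survive at low temperature with about one equivalent of reagent.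

**Step 10**
Reactants: 21 5-hydroxy-3,7-dimethoxy-2-(2,3,4,6-tetramethoxyphenyl)-4H-chromen-4-one
Product: 22 2-(2,4-dimethoxy-3,6-dioxocyclohexa-1,4-dien-1-yl)-5-hydroxy-3,7-dimethoxy-4H-chromen-4-one (target)
Conditions: (NH4)2Ce(NO3)6 (2.5 equiv), MeCN–H2O, 0 °C
Reagents that add atoms: water, O
Why: oxidative demethylation of a para-dimethoxyarene by tetravalent cerium, in which ring B is by far the most electron-rich ring, water attacks its radical cation at the methoxy-bearing C3' and C6' (the only para-related oxygenated pair) and loss of two molecules of methanol gives the 2,6-dimethoxy-para-quinone, while the chelated, acyl-deactivated phenol of ring A should be left alone.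

**Compound list**
1 | 3,5-dimethoxyphenol | COc1cc(O)cc(OC)c1 | starting material
2 | 3,5-dimethoxyphenyl N-isopropylcarbamate | COc1cc(OC)cc(OC(=O)NC(C)C)c1 | intermediate
3 | 3,5-dimethoxyphenyl N-isopropyl-N-(trimethylsilyl)carbamate (not isolated) | COc1cc(OC)cc(OC(=O)N(C(C)C)[Si](C)(C)C)c1 | intermediate
4 | 2-lithio-3,5-dimethoxyphenyl N-isopropyl-N-(trimethylsilyl)carbamate (not isolated) | [Li]c1c(OC)cc(OC)cc1OC(=O)N(C(C)C)[Si](C)(C)C | intermediate
5 | 3,5-dimethoxy-2-(trimethylsilyl)phenyl N-isopropyl-N-(trimethylsilyl)carbamate (not isolated) | COc1cc(OC)c([Si](C)(C)C)c(OC(=O)N(C(C)C)[Si](C)(C)C)c1 | intermediate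
6 | 3,5-dimethoxy-2-(trimethylsilyl)phenyl N-isopropylcarbamate | COc1cc(OC)c([Si](C)(C)C)c(OC(=O)NC(C)C)c1 | intermediate
7 | 3,5-dimethoxy-2-(trimethylsilyl)phenol (as its DBU-H phenoxide, not isolated) | COc1cc(OC)c([Si](C)(C)C)c(O)c1 | intermediate
8 | 3,5-dimethoxy-2-(trimethylsilyl)phenyl trifluoromethanesulfonate | COc1cc(OC)c([Si](C)(C)C)c(OS(=O)(=O)C(F)(F)F)c1 | intermediate
9 | 1,2,3,5-tetramethoxybenzene | COc1cc(OC)c(OC)c(OC)c1 | starting material
10 | N,2-dimethoxy-N-methylacetamide | COCC(=O)N(C)OC | starting material
11 | 2,3,4,6-tetramethoxyphenyllithium (not isolated) | [Li]c1c(OC)cc(OC)c(OC)c1OC | intermediate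
12 | 2-methoxy-1-(2,3,4,6-tetramethoxyphenyl)ethan-1-one | COCC(=O)c1c(OC)cc(OC)c(OC)c1OC | intermediate
13 | dimethyl carbonate | COC(=O)OC | starting material
14 | methyl 2-methoxy-3-oxo-3-(2,3,4,6-tetramethoxyphenyl)propanoate (racemic) | COC(=O)C(OC)C(=O)c1c(OC)cc(OC)c(OC)c1OC | intermediate
15 | potassium enolate of 14 (not isolated) | [K+].COC(=O)C(OC)=C([O-])c1c(OC)cc(OC)c(OC)c1OC | intermediate
16 | methyl (E)-2,3-dimethoxy-3-(2,3,4,6-tetramethoxyphenyl)prop-2-enoate | COC(=O)/C(OC)=C(\OC)c1c(OC)c(OC)c(OC)cc1OC | intermediate
17 | (E)-2,3-dimethoxy-3-(2,3,4,6-tetramethoxyphenyl)prop-2-enoic acid | OC(=O)/C(OC)=C(\OC)c1c(OC)c(OC)c(OC)cc1OC | intermediate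
18 | 3,5-dimethoxybenzyne (not isolated) | COC1=CC(OC)=CC#C1 | intermediate
19 | cesium 2-[(E)-2,3-dimethoxy-3-(2,3,4,6-tetramethoxyphenyl)prop-2-enoyl]-3,5-dimethoxyphenoxide (not isolated) | [Cs+].COc1cc([O-])c(C(=O)/C(OC)=C(\OC)c2c(OC)c(OC)c(OC)cc2OC)c(OC)c1 | intermediate
20 | 3,5,7-trimethoxy-2-(2,3,4,6-tetramethoxyphenyl)-4H-chromen-4-one | COc1cc(OC)c2c(=O)c(OC)c(-c3c(OC)c(OC)c(OC)cc3OC)oc2c1 | intermediate
21 | 5-hydroxy-3,7-dimethoxy-2-(2,3,4,6-tetramethoxyphenyl)-4H-chromen-4-one | COc1cc(O)c2c(=O)c(OC)c(-c3c(OC)c(OC)c(OC)cc3OC)oc2c1 | intermediate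
22 | 2-(2,4-dimethoxy-3,6-dioxocyclohexa-1,4-dien-1-yl)-5-hydroxy-3,7-dimethoxy-4H-chromen-4-one | COC1=CC(=O)C(c2oc3cc(OC)cc(O)c3c(=O)c2OC)=C(OC)C1=O | target

**Step count**
Total: 10 steps. Longest linear sequence: 7 steps (steps 4, 5, 6, 7, 8, 9, 10); the aryne precursor branch is 3 steps (steps 1 to 3).

**Steps most likely to fail**

1. Step 8. The aryl anion formed after carboxylate addition may be protonated, or may add too slowly to the hindered, vinylogous-carbonate-like ester carbonyl, so that O-arylation without acyl transfer takes over; ring closure at the crowded C2 may also stall. The fallback builds ring C by known Baker–Venkataraman-type chemistry from the same two arenes; it sets out from 1 and 9 and comes back at 20. Phenol 1 would be acylated ortho to the hydroxyl with methoxyacetic acid in BF3·OEt2 (ester formation and Fries shift under boron chelation) to give 1-(2-hydroxy-4,6-dimethoxyphenyl)-2-methoxyethan-1-one F1. Arene 9 would be lithiated as in step 4 and the aryllithium 11 quenched with CO2 to give 2,3,4,6-tetramethoxybenzoic acid F2, which (COCl)2 with catalytic DMF would convert into 2,3,4,6-tetramethoxybenzoyl chloride F3. The lithium dianion of F1 (LiN(SiMe3)2, THF, −78 °C) would be C-acylated by F3 to give 1-(2-hydroxy-4,6-dimethoxyphenyl)-2-methoxy-3-(2,3,4,6-tetramethoxyphenyl)propane-1,3-dione F4. Acid-catalysed cyclodehydration (catalytic H2SO4, AcOH, warm) would then give 20.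

2. Step 6. The ambident enolate may be methylated at carbon, or conversion may be poor because of the hindered ketone oxygen. The fallback forms the enol ether under acid catalysis, where only oxygen can be functionalised; it sets out from 14 and comes back at 16. Treatment of 14 with HC(OMe)3 and catalytic TsOH in MeOH at reflux would give the dimethyl ketal methyl 2,3,3-trimethoxy-3-(2,3,4,6-tetramethoxyphenyl)propanoate F5, and heating F5 with catalytic TsOH in toluene with removal of methanol would give 16.

3. Step 10. The oxidant may attack the free phenol of ring A, or ring B may be oxidised to an ortho-quinone or at its C5' C–H position instead of the para pair. The fallback reverses the last two operations so that no free phenol is present during oxidation; it sets out from 20 and comes back at 22. Oxidation of 20 with (NH4)2Ce(NO3)6 in MeCN–H2O would give 2-(2,4-dimethoxy-3,6-dioxocyclohexa-1,4-dien-1-yl)-3,5,7-trimethoxy-4H-chromen-4-one F6. One equivalent of BCl3 at −78 °C would then cleave the C5 methyl ether at the most Lewis-basic site, the pyrone carbonyl chelate, to give 22.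

**Further compounds**
F1 | step 8 | 1-(2-hydroxy-4,6-dimethoxyphenyl)-2-methoxyethan-1-one | COCC(=O)c1c(O)cc(OC)cc1OC
F2 | step 8 | 2,3,4,6-tetramethoxybenzoic acid | COc1cc(OC)c(C(=O)O)c(OC)c1OC
F3 | step 8 | 2,3,4,6-tetramethoxybenzoyl chloride | COc1cc(OC)c(C(Cl)=O)c(OC)c1OC
F4 | step 8 | 1-(2-hydroxy-4,6-dimethoxyphenyl)-2-methoxy-3-(2,3,4,6-tetramethoxyphenyl)propane-1,3-dione | COc1cc(O)c(C(=O)C(OC)C(=O)c2c(OC)cc(OC)c(OC)c2OC)c(OC)c1
F5 | step 6 | methyl 2,3,3-trimethoxy-3-(2,3,4,6-tetramethoxyphenyl)propanoate | COC(=O)C(OC)C(OC)(OC)c1c(OC)c(OC)c(OC)cc1OC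
F6 | step 10 | 2-(2,4-dimethoxy-3,6-dioxocyclohexa-1,4-dien-1-yl)-3,5,7-trimethoxy-4H-chromen-4-one | COC1=CC(=O)C(c2oc3cc(OC)cc(OC)c3c(=O)c2OC)=C(OC)C1=O
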